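**Strategy**

Ring B is 1,3,5-trisubstituted: the methoxy oxygen on C1, the CH2CH2 chain to ring A on C3 and the ether oxygen to ring C on C5. A 3-alkyl-5-oxy-phenol of this kind is the product of a vinylketene plus an oxygenated alkyne, so ring B is disconnected at C1–C6 and C4–C5. In one thermal operation a 3-(arylethyl)cyclobutenone carrying ring A is joined to the ethynyl ether of the rings C–D bibenzyl phenol; ring B forms as a phenol with the diaryl ether oxygen already attached. Both partners use 4-(benzyloxy)benzyl bromide. O-Methylation and a single BCl3 deprotection then give the target.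

Key step: step 10

Remark: the target has no stereocentre. The only stereo-elements in the route are the (E) double bond of 11 and the cis arrangement needed in dienylketene 17, and both disappear in the transformation that follows.

**Route**

Step 1
Reactants: 1 4-(benzyloxy)benzyl bromide
Product: 2 [4-(4-benzyloxyphenyl)but-1-yn-1-yl]trimethylsilane
Conditions: 1-(trimethylsilyl)propyne, n-BuLi, THF, −78 → −20 °C; then 1, −78 → 25 °C
Reagents that add atoms: 1-(trimethylsilyl)propyne, CC#C[Si](C)(C)C
Why: The silyl-capped propargyllithium should be alkylated at its CH2 terminus by the reactive benzylic bromide (SN2 propargylic alkylation), the silyl group suppressing allene formation.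

Step 2
Reactants: 2 [4-(4-benzyloxyphenyl)but-1-yn-1-yl]trimethylsilane
Product: 3 1-(benzyloxy)-4-(but-3-yn-1-yl)benzene
Conditions: K2CO3 (cat.), MeOH–THF, 25 °C
Reagents that add atoms: none
Why: Methoxide-mediated protodesilylation of the alkynyl C–Si bond is fast and should leave the benzyl ether untouched.

Step 3
Reactants: 3 1-(benzyloxy)-4-(but-3-yn-1-yl)benzene
Product: 4 3-[2-(4-benzyloxyphenyl)ethyl]-4,4-dichlorocyclobut-2-en-1-one
Conditions: Cl3CCOCl, Zn(Cu), Et2O–DME, 25 °C
Reagents that add atoms: trichloroacetyl chloride, O=C(Cl)C(Cl)(Cl)Cl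
Why: Dichloroketene generated in the flask should undergo the regioselective [2+2] ketene–alkyne cycloaddition, the unsubstituted alkyne carbon bonding to the ketene carbonyl carbon so that the chain ends up on C3.

Step 4
Reactants: 4 3-[2-(4-benzyloxyphenyl)ethyl]-4,4-dichlorocyclobut-2-en-1-one
Product: 5 3-[2-(4-benzyloxyphenyl)ethyl]cyclobut-2-en-1-one
Conditions: Zn, AcOH, TMEDA, EtOH, 0 → 25 °C
Reagents that add atoms: none
Why: Zinc reductive dechlorination of the α,α-dichloro ketone under buffered AcOH–TMEDA conditions should remove both chlorines without shifting the ring double bond or cleaving the benzyl ether.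

Step 5
Reactants: 6 2,4-dimethoxy-6-methylbenzoic acid
Product: 7 tert-butyl 2,4-dimethoxy-6-methylbenzoate
Conditions: Cl3CC(=NH)OtBu, CH2Cl2–cyclohexane, 25 °C
Reagents that add atoms: tert-butyl 2,2,2-trichloroacetimidate, CC(C)(C)OC(=N)C(Cl)(Cl)Cl
Why: Imidate esterification alkylates the carboxyl oxygen, so it should not be hindered by the two ortho substituents and needs no strong acid that could decarboxylate the electron-rich acid.

Step 6
Reactants: 7 tert-butyl 2,4-dimethoxy-6-methylbenzoate; 1 4-(benzyloxy)benzyl bromide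
Product: 9 tert-butyl 2-[2-(4-benzyloxyphenyl)ethyl]-4,6-dimethoxybenzoate, via benzylic lithium species 8 (not isolated)
Conditions: LDA, THF, −78 °C; then 1, −78 → 0 °C
Reagents that add atoms: none
Why: Lateral lithiation of the ortho-toluate gives an ester-stabilised benzylic anion that should be alkylated by the benzylic bromide (SN2), while the bulky tert-butyl ester resists self-condensation.

Step 7
Reactants: 9 tert-butyl 2-[2-(4-benzyloxyphenyl)ethyl]-4,6-dimethoxybenzoate
Product: 10 tert-butyl 2-[2-(4-hydroxyphenyl)ethyl]-4,6-dimethoxybenzoate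
Conditions: H2 (1 atm), 10% Pd/C, EtOAc, 25 °C
Reagents that add atoms: none
Why: Catalytic hydrogenolysis should cleave the benzyl aryl ether selectively, the tert-butyl ester and methyl ethers being inert.

Step 8
Reactants: 10 tert-butyl 2-[2-(4-hydroxyphenyl)ethyl]-4,6-dimethoxybenzoate
Product: 11 tert-butyl 2-[2-[4-[(E)-1,2-dichloroethenyl]oxyphenyl]ethyl]-4,6-dimethoxybenzoate
Conditions: Cl2C=CHCl, K2CO3, DMF, 70 °C
Reagents that add atoms: trichloroethylene, ClC=C(Cl)Cl
Why: The phenoxide should add anti to dichloroacetylene formed in the flask from trichloroethylene and base (nucleophilic vinylation), which fixes the (E) geometry of the dichlorovinyl ether.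

Step 9
Reactants: 11 tert-butyl 2-[2-[4-[(E)-1,2-dichloroethenyl]oxyphenyl]ethyl]-4,6-dimethoxybenzoate
Product: 14 tert-butyl 2-[2-(4-ethynyloxyphenyl)ethyl]-4,6-dimethoxybenzoate, via chloroethynyl ether 12 (not isolated), via lithium acetylide 13 (not isolated)
Conditions: n-BuLi (2.2 equiv), Et2O, −78 °C; then MeOH, −78 °C; crude 14 taken on at once
Reagents that add atoms: none
Why: In this trichloroethylene route to ynol ethers, butyllithium removes the vinyl proton with loss of chloride, a second equivalent effects chlorine–lithium exchange and methanol protonates the acetylide, and at −78 °C these fast events should outrun attack on the doubly ortho-substituted tert-butyl ester.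

Step 10
Reactants: 5 3-[2-(4-benzyloxyphenyl)ethyl]cyclobut-2-en-1-one; 14 tert-butyl 2-[2-(4-ethynyloxyphenyl)ethyl]-4,6-dimethoxybenzoate
Product: 19 tert-butyl 2-[2-[4-[3-[2-(4-benzyloxyphenyl)ethyl]-5-hydroxyphenoxy]phenyl]ethyl]-4,6-dimethoxybenzoate, via vinylketene 15 (not isolated), via 4-vinylcyclobutenone 16 (not isolated), via dienylketene 17 (not isolated), via cyclohexa-2,4-dienone 18 (not isolated)
Conditions: 5 (1.3 equiv), toluene (0.2 M), 80 °C; then KOH, MeOH, 25 °C
Reagents that add atoms: none
Why: Proposed new method: at 80 °C cyclobutenone 5 should open by four-electron electrocyclic cleavage to vinylketene 15, whose ketene C=C adds ynol ether 14 in a [2+2] cycloaddition to give 4-vinylcyclobutenone 16, which reopens to dienylketene 17, closes to dienone 18 and enolises to phenol 19. The closest known reaction is the Danheiser benzannulation of cyclobutenones with alkoxy- and silyloxyacetylenes to resorcinol monoethers; an aryloxyacetylene is a weaker donor but is polarised in the same sense and, unlike alkyl ynol ethers, cannot lose an alkene by retro-ene fragmentation on heating. Ring B is closed by a thermal six-electron disrotatory electrocyclisation of 17 that re-forms C1–C2, after the [2+2] step has made the two new skeletal bonds C1–C6 and C4–C5. No stereocentre is created in the product, since the single sp3 centre of 16 is lost on ring opening. The selectivity needed is the orientation of the [2+2] addition, secured by the ether oxygen of 14, which makes the terminal CH carbon nucleophilic so that it bonds to the ketene carbonyl carbon and places the aryloxy group on C5 and the arylethyl chain on C3, each meta to the new hydroxyl. Reversible opening of 16 should funnel material through the dienylketene geometry that can cyclise, and the final KOH treatment frees any phenol acylated by surplus ketene.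

Step 11
Reactants: 19 tert-butyl 2-[2-[4-[3-[2-(4-benzyloxyphenyl)ethyl]-5-hydroxyphenoxy]phenyl]ethyl]-4,6-dimethoxybenzoate
Product: 20 tert-butyl 2-[2-[4-[3-[2-(4-benzyloxyphenyl)ethyl]-5-methoxyphenoxy]phenyl]ethyl]-4,6-dimethoxybenzoate
Conditions: MeI, K2CO3, acetone, 50 °C
Reagents that add atoms: iodomethane, CI
Why: Williamson O-methylation of the only free phenol under mild carbonate conditions should leave the ester and the ethers unchanged.

Step 12
Reactants: 20 tert-butyl 2-[2-[4-[3-[2-(4-benzyloxyphenyl)ethyl]-5-methoxyphenoxy]phenyl]ethyl]-4,6-dimethoxybenzoate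
Product: 21 2-hydroxy-6-[2-[4-[3-[2-(4-hydroxyphenyl)ethyl]-5-methoxyphenoxy]phenyl]ethyl]-4-methoxybenzoic acid (CNP0188714.0)
Conditions: BCl3 (6 equiv), C6HMe5 (4 equiv), CH2Cl2, −78 → 0 °C; then MeOH–H2O, 0 °C
Reagents that add atoms: none
Why: In this Lewis acid dealkylation BCl3 should cleave the benzyl ether with pentamethylbenzene trapping the benzyl cation, remove the tert-butyl ester, and demethylate only the methoxy group ortho to the carboxyl through a six-membered boron chelate, leaving the two unchelated methyl ethers and the diaryl ether intact.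

**Compound list**

1 | 4-(benzyloxy)benzyl bromide | BrCc1ccc(OCc2ccccc2)cc1 | starting material
2 | [4-(4-benzyloxyphenyl)but-1-yn-1-yl]trimethylsilane | C[Si](C)(C)C#CCCc1ccc(OCc2ccccc2)cc1 | intermediate
3 | 1-(benzyloxy)-4-(but-3-yn-1-yl)benzene | C#CCCc1ccc(OCc2ccccc2)cc1 | intermediate
4 | 3-[2-(4-benzyloxyphenyl)ethyl]-4,4-dichlorocyclobut-2-en-1-one | O=C1C=C(CCc2ccc(OCc3ccccc3)cc2)C1(Cl)Cl | intermediate
5 | 3-[2-(4-benzyloxyphenyl)ethyl]cyclobut-2-en-1-one | O=C1C=C(CCc2ccc(OCc3ccccc3)cc2)C1 | intermediate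
6 | 2,4-dimethoxy-6-methylbenzoic acid | Cc1cc(OC)cc(OC)c1C(=O)O | starting material
7 | tert-butyl 2,4-dimethoxy-6-methylbenzoate | Cc1cc(OC)cc(OC)c1C(=O)OC(C)(C)C | intermediate
8 | tert-butyl 2-(lithiomethyl)-4,6-dimethoxybenzoate (formed in the flask) | [Li]Cc1cc(OC)cc(OC)c1C(=O)OC(C)(C)C | intermediate
9 | tert-butyl 2-[2-(4-benzyloxyphenyl)ethyl]-4,6-dimethoxybenzoate | COc1cc(CCc2ccc(OCc3ccccc3)cc2)c(C(=O)OC(C)(C)C)c(OC)c1 | intermediate
10 | tert-butyl 2-[2-(4-hydroxyphenyl)ethyl]-4,6-dimethoxybenzoate | COc1cc(CCc2ccc(O)cc2)c(C(=O)OC(C)(C)C)c(OC)c1 | intermediate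
11 | tert-butyl 2-[2-[4-[(E)-1,2-dichloroethenyl]oxyphenyl]ethyl]-4,6-dimethoxybenzoate | Cl/C=C(/Cl)Oc1ccc(CCc2cc(OC)cc(OC)c2C(=O)OC(C)(C)C)cc1 | intermediate
12 | tert-butyl 2-[2-[4-(chloroethynyloxy)phenyl]ethyl]-4,6-dimethoxybenzoate (formed in the flask) | ClC#COc1ccc(CCc2cc(OC)cc(OC)c2C(=O)OC(C)(C)C)cc1 | intermediate
13 | lithium acetylide of 14 (formed in the flask) | [Li]C#COc1ccc(CCc2cc(OC)cc(OC)c2C(=O)OC(C)(C)C)cc1 | intermediate
14 | tert-butyl 2-[2-(4-ethynyloxyphenyl)ethyl]-4,6-dimethoxybenzoate | C#COc1ccc(CCc2cc(OC)cc(OC)c2C(=O)OC(C)(C)C)cc1 | intermediate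
15 | vinylketene 5-(4-benzyloxyphenyl)-3-methylidenepent-1-en-1-one (formed in the flask) | O=C=CC(=C)CCc1ccc(OCc2ccccc2)cc1 | intermediate
16 | racemic 4-vinylcyclobutenone: 4-[4-(4-benzyloxyphenyl)but-1-en-2-yl]cyclobut-2-en-1-one bearing on C3 the aryloxy group of 14 (formed in the flask) | O=C1C=C(Oc2ccc(CCc3cc(OC)cc(OC)c3C(=O)OC(C)(C)C)cc2)C1C(=C)CCc4ccc(OCc5ccccc5)cc4 | intermediate
17 | dienylketene: 5-[2-(4-benzyloxyphenyl)ethyl]hexa-1,3,5-trien-1-one bearing on C3 the aryloxy group of 14, ketene carbon and C5 cis across C3=C4 (formed in the flask) | O=C=C/C(Oc2ccc(CCc3cc(OC)cc(OC)c3C(=O)OC(C)(C)C)cc2)=C\C(=C)CCc4ccc(OCc5ccccc5)cc4 | intermediate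
18 | 5-[2-(4-benzyloxyphenyl)ethyl]cyclohexa-2,4-dien-1-one bearing on C3 the aryloxy group of 14 (formed in the flask) | O=C1C=C(Oc2ccc(CCc3cc(OC)cc(OC)c3C(=O)OC(C)(C)C)cc2)C=C(CCc4ccc(OCc5ccccc5)cc4)C1 | intermediate
19 | tert-butyl 2-[2-[4-[3-[2-(4-benzyloxyphenyl)ethyl]-5-hydroxyphenoxy]phenyl]ethyl]-4,6-dimethoxybenzoate | Oc1cc(CCc2ccc(OCc3ccccc3)cc2)cc(Oc2ccc(CCc3cc(OC)cc(OC)c3C(=O)OC(C)(C)C)cc2)c1 | intermediate
20 | tert-butyl 2-[2-[4-[3-[2-(4-benzyloxyphenyl)ethyl]-5-methoxyphenoxy]phenyl]ethyl]-4,6-dimethoxybenzoate | COc1cc(CCc2ccc(OCc3ccccc3)cc2)cc(Oc2ccc(CCc3cc(OC)cc(OC)c3C(=O)OC(C)(C)C)cc2)c1 | intermediate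
21 | 2-hydroxy-6-[2-[4-[3-[2-(4-hydroxyphenyl)ethyl]-5-methoxyphenoxy]phenyl]ethyl]-4-methoxybenzoic acid | COc1cc(CCc2ccc(O)cc2)cc(Oc2ccc(CCc3cc(OC)cc(O)c3C(=O)O)cc2)c1 | target

**Step count and risk**

Total steps: 12. Longest linear sequence: 8 steps (steps 5 to 12, from 6 to 21).

Steps most likely to fail:

1. Step 10. The aryloxyacetylene may polymerise on heating, or it may be too weak a ketenophile, so that the vinylketene dimerises before the [2+2] addition takes place. Fallback: the fallback sets out from phenol 10 and returns at methyl ether 20, making the diaryl ether by Ullmann coupling on a preformed ring B. Bromide 1 and PPh3 (toluene, reflux) should give (4-benzyloxybenzyl)triphenylphosphonium bromide F1. Wittig reaction of F1 with commercial 3-bromo-5-methoxybenzaldehyde (COc1cc(Br)cc(C=O)c1; KOtBu, THF, 0 → 25 °C) should give 1-[2-(4-benzyloxyphenyl)ethenyl]-3-bromo-5-methoxybenzene F2 as an E/Z mixture. Diimide reduction (TsNHNH2, NaOAc, aqueous DME, reflux) should saturate the alkene without touching the C–Br bond or the benzyl ether, giving 1-[2-(4-benzyloxyphenyl)ethyl]-3-bromo-5-methoxybenzene F3. Coupling of F3 with phenol 10 (CuI, N,N-dimethylglycine, Cs2CO3, dioxane, 90 °C) should give 20 directly, and step 12 follows.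

2. Step 9. Butyllithium may add to the ester carbonyl or metalate the benzylic position beside ring D in competition with the elimination–exchange sequence, and the terminal ynol ether may decompose during work-up. Fallback: the fallback sets out from phenol 10 and returns at ynol ether 14 without a nucleophilic organolithium. Chan–Lam vinylation of 10 (Cu(OAc)2, pyridine, 2,4,6-trivinylcyclotriboroxane–pyridine complex, CH2Cl2, 25 °C) should give tert-butyl 2-[2-(4-ethenyloxyphenyl)ethyl]-4,6-dimethoxybenzoate F4. Bromine addition (Br2, CH2Cl2, −78 °C) should give tert-butyl 2-[2-[4-(1,2-dibromoethoxy)phenyl]ethyl]-4,6-dimethoxybenzoate F5. Double dehydrobromination with the hindered amide base LDA (THF, −78 °C) should pass through tert-butyl 2-[2-[4-(2-bromoethenyloxy)phenyl]ethyl]-4,6-dimethoxybenzoate F6 to acetylide 13, which methanol protonates to 14.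

3. Step 12. The benzyl and tert-butyl cations released together may alkylate electron-rich ring B faster than the scavenger traps them, and prolonged Lewis acid exposure may cleave an unchelated methyl ether or decarboxylate the salicylic acid. Fallback: the fallback sets out from 20 and returns at target 21 by staging the deprotection. Hydrogenolysis of 20 (H2, Pd/C, EtOAc, 25 °C) should remove the benzyl group under neutral conditions to give tert-butyl 2-[2-[4-[3-[2-(4-hydroxyphenyl)ethyl]-5-methoxyphenoxy]phenyl]ethyl]-4,6-dimethoxybenzoate F7. BCl3 (CH2Cl2, −78 → 0 °C) should then cleave only the tert-butyl ester and the chelated ortho methyl ether of F7 to give 21.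

**Further compounds**

F1 | step 10 | (4-benzyloxybenzyl)triphenylphosphonium bromide | [Br-].c1ccc(cc1)[P+](Cc1ccc(OCc2ccccc2)cc1)(c1ccccc1)c1ccccc1
F2 | step 10 | 1-[2-(4-benzyloxyphenyl)ethenyl]-3-bromo-5-methoxybenzene (E/Z mixture) | COc1cc(Br)cc(C=Cc2ccc(OCc3ccccc3)cc2)c1
F3 | step 10 | 1-[2-(4-benzyloxyphenyl)ethyl]-3-bromo-5-methoxybenzene | COc1cc(Br)cc(CCc2ccc(OCc3ccccc3)cc2)c1
F4 | step 9 | tert-butyl 2-[2-(4-ethenyloxyphenyl)ethyl]-4,6-dimethoxybenzoate | C=COc1ccc(CCc2cc(OC)cc(OC)c2C(=O)OC(C)(C)C)cc1
F5 | step 9 | tert-butyl 2-[2-[4-(1,2-dibromoethoxy)phenyl]ethyl]-4,6-dimethoxybenzoate (racemic) | BrCC(Br)Oc1ccc(CCc2cc(OC)cc(OC)c2C(=O)OC(C)(C)C)cc1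
F6 | step 9 | tert-butyl 2-[2-[4-(2-bromoethenyloxy)phenyl]ethyl]-4,6-dimethoxybenzoate (E/Z mixture, formed in the flask) | BrC=COc1ccc(CCc2cc(OC)cc(OC)c2C(=O)OC(C)(C)C)cc1
F7 | step 12 | tert-butyl 2-[2-[4-[3-[2-(4-hydroxyphenyl)ethyl]-5-methoxyphenoxy]phenyl]ethyl]-4,6-dimethoxybenzoate | COc1cc(CCc2ccc(O)cc2)cc(Oc2ccc(CCc3cc(OC)cc(OC)c3C(=O)OC(C)(C)C)cc2)c1
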